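## The problem

Target 40 is a dibenzylbutyrolactone in which both benzyl groups are 5-substituted guaiacyl rings. Ring B carries at C5 the arm ring A–C(=O)–CH(CH2OH)–, and ring C is closed through its phenol oxygen and C5 into a trans-2-aryl-3-(hydroxymethyl)-2,3-dihydrobenzofuran that bears ring D. The five stereocentres fall into three groups insulated from one another by CH2 groups and arenes: the lactone pair (Cα R, Cβ R, trans), the dihydrobenzofuran pair (C2 S, C3 R, trans) and the single arm methine (S). No group can steer another, so three independent sources of asymmetry are needed; inside a group, Cβ can set Cα (alkylation anti to the β-substituent) and C3 can set C2 (reversible benzylic ring closure to the trans isomer). The arm methine is the fragile point: it is benzylic, α to an aryl ketone and β to a free hydroxyl, so base epimerises it and opens retro-aldol loss of formaldehyde or dehydration, and the ketone should therefore appear late and under near-neutral conditions. The lactone excludes strong hydride donors and hard nucleophiles once it exists, and the C2–O bond of the dihydrobenzofuran is a p-oxygenated benzyl ether that tolerates neither strong acid, quinone oxidants nor long hydrogenolysis. Three phenols and two primary alcohols must be masked so that the secondary carbinol precursor of the ketone can be addressed alone. The handle for the key step is the lactone β-carbon: it carries the ring B CH2, the OCH2 carbon and the α-CH2, so it is the methine of a 2-(arylmethyl)succinic acid whose two carboxyls differ, and the corresponding flat alkene 5 arises in one step from a ring B aldehyde and dimethyl succinate with the carboxyls already differentiated and placed to chelate a hydrogenation catalyst.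

## Retrosynthesis

40 ⇒ 39 ⇒ 38 ⇒ 37. No skeletal bond is cut. The two benzyl ethers (rings A and B) and three silyl ethers (two primary alcohols, ring D phenol) are put back, and the ketone is traced to the secondary carbinol 37. Against the neighbouring cut, the ring A–C(=O) bond, this keeps the arm methine a non-acidic benzylic CH until three steps from the end. The forward steps must be non-basic: buffered Dess–Martin oxidation, HF·pyridine, neutral hydrogenolysis.

37 ⇒ 36 ⇒ 20 + 34. The bond between the lactone α-carbon and the ring C CH2 is cut (36 is the triethylsilyl ether of 37). A cut at Cβ–CH2 would demand a stereocentre-forming step on the whole skeleton, whereas here Cβ is in place and sends the electrophile to the opposite face. The molecule is halved into lactone 20 and benzylic bromide 34, each with two stereocentres. The forward step is a trans C-alkylation of a lactone lithium enolate with every hydroxyl silylated.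

20 ⇒ 18 ⇒ 17 ⇒ 14 + 15. The arm is cut between its methine and the ring A carbinol carbon, the aldol bond of a 1,2-diaryl-1,3-diol; the auxiliary-bound carbonyl of 17 is the later CH2OH. The neighbouring cuts (acylating ring A with an α-aryl acid derivative, or arylating a ring A ketone enolate) both put the methine next to a carbonyl under base. The precursors are imide 14, whose arm is achiral, and commercial aldehyde 15. Required are a syn aldol with the enolate face fixed by the (R)-oxazolidinone, and a reductive release of the auxiliary that spares the lactone.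

14 ⇒ 12 ⇒ 11 ⇒ 9 + 10. The ring B–CH2 bond of the arylacetic acid is cut back to the aryl bromide of lactone 9 and the Reformatsky reagent 10. An acetic acid chain carried through the condensation would expose its acidic CH2 to methoxide and aldehyde; a bromide is silent there and in the hydrogenation. Lactone 9 is small and has one stereocentre. Required is a palladium coupling that the lactone tolerates.

9 ⇒ 6 ⇒ 5 (key disconnection). The lactone C–O bond is opened to half-ester 6 (ester = future OCH2, acid = future carbonyl), and the C–H bonds at the methine and the benzylic carbon are removed to give alkene 5. Compared with auxiliary alkylation of a 3-arylpropanoate or conjugate addition to a butenolide, this is a catalytic step on a flat precursor whose carboxyls are already differentiated. Required is face-selective hydrogenation that leaves C–Br and the benzyl ether untouched.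

5 ⇒ 3 + 4 ⇒ 1 + 2. The C=C bond is cut to aldehyde 3 and dimethyl succinate 4 (Stobbe condensation), and 3 to 5-bromovanillin 1 and benzyl bromide 2. The E geometry and the half-ester regiochemistry follow from the mechanism.

34 ⇒ 33 ⇒ 32 ⇒ 31 ⇒ 29. The bromide is taken back to ester 32 (reduction, bromination), the silyl groups are removed, and the C2–O bond of dihydrobenzofuran 31 is cut to diol 29 (through diphenol 30). Cuts at C2–C3 or C3–C3a lead to carbene-insertion or cycloaddition chemistry. The C–O cut leads to a 1,2-diaryl-1,3-diol of the same kind as 18, so one reaction sequence serves both arms. Required is an ionising closure in which C3 directs C2 to trans.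

29 ⇒ 28 ⇒ 26 + 15 ⇒ 24 ⇒ 23 ⇒ 22 + 10 ⇒ 21 + 2. The aldol bond is cut as before, now with the (S)-auxiliary, because C3 (R) and the ring B arm methine (S) have opposite spatial sense when their substituents are matched. Arylacetic acid 24 comes from methyl 5-bromovanillate 21 by benzylation and the same coupling with 10. The C5 ester is the future CH2Br and distinguishes this carbon from the C3 hydroxymethyl group.

## Roads not taken

Alternative 1: The cut is the ring A–carbonyl bond, made last. The S-ethyl thioester A2 (complete skeleton, hydroxyls silylated) would be coupled with the ring A boronic acid A3 under Pd2(dba)3, P(OEt)3 and copper thiophene-2-carboxylate (monovalent copper), without base, to give the pentasilyl ether A1, one fluoride step from 40.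
- Merits: the bond forms under neutral conditions, ring A arrives last, and the ketone appears at the right oxidation level with no carbinol to set and oxidise.
- Weak points: A2 must be made with its methine already α to an acyl group, so the labile centre spends several steps, one with a basic thiolate, in its most acidic form. The acyl carbon is flanked by a tertiary benzylic carbon bearing an ortho-silyloxy aryl group, which slows transmetalation and invites β-elimination of the silyloxy group or decarbonylation. Three phenolic silyl ethers would not survive the methoxide and enolate chemistry that builds the lactone, so protecting groups would have to be exchanged. The step creates no stereocentre.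
- Comparison: this road would save steps 22 and 23 of the chosen route and avoids a discarded carbinol centre; that is a real advantage in the end game. The chosen plan sets against it that the ring A bond is formed in the same aldol that fixes the methine under auxiliary control, and that the methine stays non-acidic until step 23. Both roads meet fluoride at a β-silyloxy ketone (step 24 here).

Alternative 2: The cut is the two C–H bonds at C2 and C3 of the dihydrobenzofuran. The flat benzofuran ester A5 would be hydrogenated under [Ru(cod)(2-methylallyl)2], a chiral imidazolinium salt and KOtBu to the cis ester A4 with C2 as in 40.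
- Merits: a flat precursor from benzofuran annulation, a catalytic step, C2 set directly and no auxiliary.
- Weak points: syn addition gives the cis isomer, so C3 must be inverted through the ester enolate, and that enolate can expel the C2 aryloxide (retro-oxa-Michael), which would erase C2 as well. A 2-aryl-3-alkoxycarbonyl benzofuran is a tetrasubstituted, push–pull alkene outside the best-documented substrate range. Two electron-rich benzene rings and a benzyl ether face an arene-hydrogenation catalyst under pressure.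
- Comparison: if it worked it would be clearly shorter than steps 11–20 (ten steps, stoichiometric auxiliary), and better in atom economy. The chosen plan sets against it that every step of its dihydrobenzofuran branch lies in an established substrate class, that C3 is set directly in the right sense, and that C2 follows by a reversible closure with no centre to invert. The lactone pair is untouched by this alternative.

Alternative 3: The cut is the carbinol C–H bond, with the adjacent methine fixed by dynamic kinetic resolution. The racemic β-keto ester A7 would be reduced by RuCl(p-cymene)(TsDPEN) with HCO2H and Et3N to the syn hydroxy ester A6, whose methine is C3 of 40.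
- Merits: A7 comes from one acylation of an arylacetate, α-aryl β-keto esters racemise fast, the catalyst is cheap, and A6 is the direct analogue of 28.
- Weak points: the ketone is a p-alkoxyaryl ketone, a poor hydride acceptor, next to a methine with an ortho-substituted aryl group, so rate, syn/anti ratio and enantioselectivity are hard to predict. The carbinol centre is erased in the ionising ring closure, so half of what the catalyst achieves is unused. The C5 bromide of A6 needs a formylation sequence through an aryllithium to become CH2Br, longer than steps 19–20 here.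
- Comparison: in length it is about equal to steps 11–20 and it is better in atom economy (no auxiliary, no tert-butyl ester detour). The chosen plan sets against it the predictability of the boron aldol with hindered, electron-rich partners, and the reuse of the same sequence on ring B, where this road would end in an ester reduction that the lactone of 9 does not tolerate.

Key step: step 3

Remark on the chemistry: the S,S hand of Me-DuPhos is taken to give the R acid 6, by analogy with 2-alkylidene succinic half-esters; should the first run show the opposite sense, the R,R ligand is used and nothing else changes.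

## Steps

Step 1
Reactants: 1 5-bromovanillin; 2 benzyl bromide
Product: 3 4-(benzyloxy)-3-bromo-5-methoxybenzaldehyde
Conditions: K2CO3, DMF, 60 °C
Reagents that add atoms: none
Why: Williamson etherification of the phenoxide; the benzyl ether survives methoxide at reflux, the rhodium hydrogenation, borohydride, trifluoroacetic acid and amide bases, and leaves by neutral hydrogenolysis in step 25.

Step 2
Reactants: 3 4-(benzyloxy)-3-bromo-5-methoxybenzaldehyde; 4 dimethyl succinate
Product: 5 (E)-4-[4-(benzyloxy)-3-bromo-5-methoxyphenyl]-3-(methoxycarbonyl)but-3-enoic acid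
Conditions: NaOMe (2.2 eq), MeOH, reflux; then aq. HCl; recrystallise
Reagents that add atoms: none
Why: Stobbe condensation: the succinate enolate adds to the aldehyde, the alkoxide closes onto the distal ester to a paraconic ester, and E1cB opening leaves the conjugated carboxyl as ester and the distal one as carboxylate. The E isomer (aryl trans to CO2Me) is favoured and crystallisation removes any Z isomer before the key step.

Step 3
Reactants: 5 (E)-4-[4-(benzyloxy)-3-bromo-5-methoxyphenyl]-3-(methoxycarbonyl)but-3-enoic acid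
Product: 6 (R)-3-[4-(benzyloxy)-3-bromo-5-methoxybenzyl]-4-methoxy-4-oxobutanoic acid
Conditions: H2 (5 bar), [Rh(cod)2]BF4 (1 mol%), (S,S)-Me-DuPhos (1.1 mol%), NaOMe (10 mol%), MeOH, 25 °C
Reagents that add atoms: none
Why: The carboxylate arm and the trisubstituted alkene of 5 bind cationic monovalent rhodium as a chelate in the manner of an itaconate; H2 adds oxidatively to give a trivalent rhodium dihydride, and migratory insertion followed by reductive elimination delivers both hydrogens to one alkene face, forming the C–H bond at the future lactone β-carbon and the second C–H bond of the ring B benzylic CH2. The closest known reaction type is the rhodium–bisphospholane hydrogenation of 2-alkylidene and 2-arylidene succinic 1-monoesters made by Stobbe condensation. No ring closes. The single new stereocentre is set by the catalyst: the C2-symmetric phospholane rings block two diagonal quadrants, so only one enantioface of the chelated alkene fits, and the S,S hand is chosen for the R acid. The step needs enantioface selection, which rests on two-point binding of one geometrical isomer and is secured by crystallising E-5; catalytic methoxide keeps part of the substrate as the better-binding carboxylate. It also needs chemoselectivity, which the catalyst supplies: a cationic rhodium bisphosphine at room temperature neither inserts into the aryl C–Br bond nor cleaves the benzyl ether, both of which heterogeneous palladium would attack. The R methine of 6 becomes the R β-carbon of lactone 9 and later directs Cα.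

Step 4
Reactants: 6 (R)-3-[4-(benzyloxy)-3-bromo-5-methoxybenzyl]-4-methoxy-4-oxobutanoic acid
Product: 9 (R)-4-[4-(benzyloxy)-3-bromo-5-methoxybenzyl]dihydrofuran-2(3H)-one, via potassium carboxylate 7 (not isolated), via hydroxy acid 8 (not isolated)
Conditions: KOH (1 eq), EtOH; CaCl2, NaBH4, EtOH, −10 °C → rt; then 3 M HCl, rt
Reagents that add atoms: none
Why: Carboxylate-protected ester reduction: carboxylate 7 is inert to the Ca(BH4)2 formed in the flask while the methyl ester is reduced, and acidification lets hydroxy acid 8 lactonise. The lactone carbonyl thus ends on the carbon that was the free acid, and the stereocentre, remote from all bond changes, stays R.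

Step 5
Reactants: 9 (R)-4-[4-(benzyloxy)-3-bromo-5-methoxybenzyl]dihydrofuran-2(3H)-one; 10 (2-tert-butoxy-2-oxoethyl)zinc bromide
Product: 11 tert-butyl 2-[2-(benzyloxy)-3-methoxy-5-{[(3R)-5-oxotetrahydrofuran-3-yl]methyl}phenyl]acetate
Conditions: Pd2(dba)3 (2 mol%), XPhos (8 mol%), THF, 60 °C
Reagents that add atoms: none
Why: Negishi-type coupling of a Reformatsky reagent with an aryl bromide (oxidative addition to zerovalent palladium, transmetalation of the zinc ester enolate, reductive elimination). The zinc enolate is too weakly basic to touch the lactone, and a bulky biarylphosphine copes with the ortho-benzyloxy group.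

Step 6
Reactants: 11 tert-butyl 2-[2-(benzyloxy)-3-methoxy-5-{[(3R)-5-oxotetrahydrofuran-3-yl]methyl}phenyl]acetate
Product: 12 2-[2-(benzyloxy)-3-methoxy-5-{[(3R)-5-oxotetrahydrofuran-3-yl]methyl}phenyl]acetic acid
Conditions: CF3CO2H/CH2Cl2 (1:4), 0 °C → rt
Reagents that add atoms: none
Why: Acidolysis of the tert-butyl ester with loss of 2-methylpropene; the lactone, the aryl benzyl ether and the stereocentre are inert to dilute trifluoroacetic acid at this temperature.

Step 7
Reactants: 12 2-[2-(benzyloxy)-3-methoxy-5-{[(3R)-5-oxotetrahydrofuran-3-yl]methyl}phenyl]acetic acid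
Product: 14 (R)-4-benzyl-3-{2-[2-(benzyloxy)-3-methoxy-5-{[(3R)-5-oxotetrahydrofuran-3-yl]methyl}phenyl]acetyl}oxazolidin-2-one, via mixed pivalic anhydride 13 (not isolated)
Conditions: pivaloyl chloride, Et3N, THF, −20 °C; then LiCl, (R)-4-benzyl-2-oxazolidinone, −20 °C → rt
Reagents that add atoms: (R)-4-benzyl-2-oxazolidinone O=C1N[C@H](Cc2ccccc2)CO1
Why: N-Acylation of the oxazolidinone through the mixed anhydride with LiCl and Et3N needs no strong base, so the lactone is not enolised. The (R)-auxiliary is chosen because it leads to the S arm methine.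

Step 8
Reactants: 14 (R)-4-benzyl-3-{2-[2-(benzyloxy)-3-methoxy-5-{[(3R)-5-oxotetrahydrofuran-3-yl]methyl}phenyl]acetyl}oxazolidin-2-one; 15 4-(benzyloxy)-3-methoxybenzaldehyde
Product: 17 (R)-4-benzyl-3-[(2R,3R)-2-{2-(benzyloxy)-3-methoxy-5-{[(3R)-5-oxotetrahydrofuran-3-yl]methyl}phenyl}-3-[4-(benzyloxy)-3-methoxyphenyl]-3-hydroxypropanoyl]oxazolidin-2-one, via dibutylboron enolate 16 (not isolated)
Conditions: Bu2BOTf (1.2 eq), iPr2NEt (1.4 eq), CH2Cl2, 0 °C; 15, −78 → 0 °C; then pH 7 buffer, MeOH, 30% H2O2, 0 °C
Reagents that add atoms: none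
Why: Evans syn aldol: Bu2BOTf and iPr2NEt form only the Z boron enolate of the imide, since this reagent pair does not enolise the lactone. In the closed Zimmerman–Traxler transition state the aldehyde attacks the enolate face opposite the auxiliary benzyl group, which sets the arm methine and the carbinol (2R,3R in the imide); the methine is the centre that reaches the target.

Step 9
Reactants: 17 (R)-4-benzyl-3-[(2R,3R)-2-{2-(benzyloxy)-3-methoxy-5-{[(3R)-5-oxotetrahydrofuran-3-yl]methyl}phenyl}-3-[4-(benzyloxy)-3-methoxyphenyl]-3-hydroxypropanoyl]oxazolidin-2-one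
Product: 18 (R)-4-{4-(benzyloxy)-3-[(1R,2S)-1-[4-(benzyloxy)-3-methoxyphenyl]-1,3-dihydroxypropan-2-yl]-5-methoxybenzyl}dihydrofuran-2(3H)-one
Conditions: NaBH4 (3 eq), THF/H2O (3:1), 0 °C → rt
Reagents that add atoms: none
Why: Reductive removal of the auxiliary: the imide carbonyl is far more electrophilic than the lactone and is reduced by NaBH4 in wet THF to the primary alcohol with release of the oxazolidinone, while a γ-lactone reacts only slowly. The methine is now a plain benzylic CH (S) and no longer epimerisable.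

Step 10
Reactants: 18 (R)-4-{4-(benzyloxy)-3-[(1R,2S)-1-[4-(benzyloxy)-3-methoxyphenyl]-1,3-dihydroxypropan-2-yl]-5-methoxybenzyl}dihydrofuran-2(3H)-one
Product: 20 (R)-4-{4-(benzyloxy)-3-[(1R,2S)-1-[4-(benzyloxy)-3-methoxyphenyl]-3-(tert-butyldimethylsilyloxy)-1-(triethylsilyloxy)propan-2-yl]-5-methoxybenzyl}dihydrofuran-2(3H)-one, via primary silyl ether 19 (not isolated)
Conditions: TBSCl (1.05 eq), imidazole, DMF, 0 °C; then TESCl (1.5 eq), DMAP (cat.), rt
Reagents that add atoms: tert-butyldimethylsilyl chloride CC(C)(C)[Si](C)(C)Cl; triethylsilyl chloride CC[Si](CC)(CC)Cl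
Why: Two silylations in one flask ranked by steric demand: TBSCl takes the primary alcohol first, then the smaller TESCl caps the hindered secondary benzylic alcohol. The two groups differ enough in acid lability to be removed separately in steps 22 and 24.

Step 11
Reactants: 21 methyl 3-bromo-4-hydroxy-5-methoxybenzoate (methyl 5-bromovanillate); 2 benzyl bromide
Product: 22 methyl 4-(benzyloxy)-3-bromo-5-methoxybenzoate
Conditions: K2CO3, DMF, 60 °C
Reagents that add atoms: none
Why: Williamson etherification as in step 1; this benzyl ether has to last only until step 17.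

Step 12
Reactants: 22 methyl 4-(benzyloxy)-3-bromo-5-methoxybenzoate; 10 (2-tert-butoxy-2-oxoethyl)zinc bromide
Product: 23 methyl 4-(benzyloxy)-3-(2-tert-butoxy-2-oxoethyl)-5-methoxybenzoate
Conditions: Pd2(dba)3 (2 mol%), XPhos (8 mol%), THF, 60 °C
Reagents that add atoms: none
Why: The same Negishi-type coupling of the Reformatsky reagent as in step 5; zinc enolates do not add to the methyl benzoate.

Step 13
Reactants: 23 methyl 4-(benzyloxy)-3-(2-tert-butoxy-2-oxoethyl)-5-methoxybenzoate
Product: 24 2-[2-(benzyloxy)-3-methoxy-5-(methoxycarbonyl)phenyl]acetic acid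
Conditions: CF3CO2H/CH2Cl2 (1:4), 0 °C → rt
Reagents that add atoms: none
Why: Acidolysis of the tert-butyl ester as in step 6; the methyl benzoate and the benzyl ether stay.

Step 14
Reactants: 24 2-[2-(benzyloxy)-3-methoxy-5-(methoxycarbonyl)phenyl]acetic acid
Product: 26 methyl 4-(benzyloxy)-3-{2-[(S)-4-benzyl-2-oxooxazolidin-3-yl]-2-oxoethyl}-5-methoxybenzoate, via mixed pivalic anhydride 25 (not isolated)
Conditions: pivaloyl chloride, Et3N, THF, −20 °C; then LiCl, (S)-4-benzyl-2-oxazolidinone, −20 °C → rt
Reagents that add atoms: (S)-4-benzyl-2-oxazolidinone O=C1N[C@@H](Cc2ccccc2)CO1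
Why: Mixed-anhydride N-acylation as in step 7, here with the (S)-auxiliary, because C3 of the dihydrobenzofuran (R) has the opposite spatial sense to the ring B arm methine.

Step 15
Reactants: 26 methyl 4-(benzyloxy)-3-{2-[(S)-4-benzyl-2-oxooxazolidin-3-yl]-2-oxoethyl}-5-methoxybenzoate; 15 4-(benzyloxy)-3-methoxybenzaldehyde
Product: 28 methyl 4-(benzyloxy)-3-{(2S,3S)-1-[(S)-4-benzyl-2-oxooxazolidin-3-yl]-3-[4-(benzyloxy)-3-methoxyphenyl]-3-hydroxy-1-oxopropan-2-yl}-5-methoxybenzoate, via dibutylboron enolate 27 (not isolated)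
Conditions: Bu2BOTf (1.2 eq), iPr2NEt (1.4 eq), CH2Cl2, 0 °C; 15, −78 → 0 °C; then pH 7 buffer, MeOH, 30% H2O2, 0 °C
Reagents that add atoms: none
Why: Evans syn aldol as in step 8 with the mirror-image auxiliary. The methine that becomes C3 is set (2S,3S in the imide); the carbinol centre is set too but is given up in step 17.

Step 16
Reactants: 28 methyl 4-(benzyloxy)-3-{(2S,3S)-1-[(S)-4-benzyl-2-oxooxazolidin-3-yl]-3-[4-(benzyloxy)-3-methoxyphenyl]-3-hydroxy-1-oxopropan-2-yl}-5-methoxybenzoate
Product: 29 methyl 4-(benzyloxy)-3-{(1S,2R)-1-[4-(benzyloxy)-3-methoxyphenyl]-1,3-dihydroxypropan-2-yl}-5-methoxybenzoate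
Conditions: NaBH4 (3 eq), THF/H2O (3:1), 0 °C → rt
Reagents that add atoms: none
Why: NaBH4 in wet THF reduces the imide to the primary alcohol and frees the auxiliary. An electron-rich methyl benzoate is not reduced under these conditions, which keeps C5 at the ester level and distinct from the C3 hydroxymethyl group.

Step 17
Reactants: 29 methyl 4-(benzyloxy)-3-{(1S,2R)-1-[4-(benzyloxy)-3-methoxyphenyl]-1,3-dihydroxypropan-2-yl}-5-methoxybenzoate
Product: 31 methyl (2S,3R)-2-(4-hydroxy-3-methoxyphenyl)-3-(hydroxymethyl)-7-methoxy-2,3-dihydrobenzofuran-5-carboxylate, via diphenol diol 30 (not isolated)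
Conditions: H2 (1 atm), Pd/C, EtOAc, rt; filter; then TsOH·H2O (10 mol%), rt
Reagents that add atoms: none
Why: Hydrogenolysis frees both phenols, since aryl benzyl ethers cleave much faster than a benzylic hydroxyl in neutral ethyl acetate; catalytic acid then ionises the p-hydroxybenzylic alcohol to a quinone methide, which the ring C phenol captures in a 5-exo-trig closure of the C2–O bond. C3 (R, from the aldol) controls C2: the closure is reversible under acid and the 2,3-trans isomer (C2 S) is the stable one whatever the carbinol configuration. Mild acid and short contact keep E1 loss of the C3 proton from competing.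

Step 18
Reactants: 31 methyl (2S,3R)-2-(4-hydroxy-3-methoxyphenyl)-3-(hydroxymethyl)-7-methoxy-2,3-dihydrobenzofuran-5-carboxylate
Product: 32 methyl (2S,3R)-2-[4-(tert-butyldimethylsilyloxy)-3-methoxyphenyl]-3-[(tert-butyldimethylsilyloxy)methyl]-7-methoxy-2,3-dihydrobenzofuran-5-carboxylate
Conditions: TBSCl (2.5 eq), imidazole, DMF, rt
Reagents that add atoms: tert-butyldimethylsilyl chloride CC(C)(C)[Si](C)(C)Cl
Why: Silylation of the phenol and the primary alcohol with excess TBSCl; both must be masked before the amide base of step 21 and both leave together in step 24.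

Step 19
Reactants: 32 methyl (2S,3R)-2-[4-(tert-butyldimethylsilyloxy)-3-methoxyphenyl]-3-[(tert-butyldimethylsilyloxy)methyl]-7-methoxy-2,3-dihydrobenzofuran-5-carboxylate
Product: 33 {(2S,3R)-2-[4-(tert-butyldimethylsilyloxy)-3-methoxyphenyl]-3-[(tert-butyldimethylsilyloxy)methyl]-7-methoxy-2,3-dihydrobenzofuran-5-yl}methanol
Conditions: iBu2AlH (2.5 eq), CH2Cl2, −78 °C; aq. potassium sodium tartrate
Reagents that add atoms: none
Why: iBu2AlH reduces the methyl benzoate to the benzylic alcohol at low temperature; the silyl ethers and the dihydrobenzofuran are inert.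

Step 20
Reactants: 33 {(2S,3R)-2-[4-(tert-butyldimethylsilyloxy)-3-methoxyphenyl]-3-[(tert-butyldimethylsilyloxy)methyl]-7-methoxy-2,3-dihydrobenzofuran-5-yl}methanol
Product: 34 (2S,3R)-5-(bromomethyl)-2-[4-(tert-butyldimethylsilyloxy)-3-methoxyphenyl]-3-[(tert-butyldimethylsilyloxy)methyl]-7-methoxy-2,3-dihydrobenzofuran
Conditions: CBr4, PPh3, CH2Cl2, 0 °C
Reagents that add atoms: carbon tetrabromide BrC(Br)(Br)Br
Why: Appel reaction under neutral conditions converts the only free (benzylic) alcohol into the bromide without acid that would endanger the silyl ethers. The p-oxygenated benzylic bromide is reactive and is used without storage.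

Step 21
Reactants: 20 (R)-4-{4-(benzyloxy)-3-[(1R,2S)-1-[4-(benzyloxy)-3-methoxyphenyl]-3-(tert-butyldimethylsilyloxy)-1-(triethylsilyloxy)propan-2-yl]-5-methoxybenzyl}dihydrofuran-2(3H)-one; 34 (2S,3R)-5-(bromomethyl)-2-[4-(tert-butyldimethylsilyloxy)-3-methoxyphenyl]-3-[(tert-butyldimethylsilyloxy)methyl]-7-methoxy-2,3-dihydrobenzofuran
Product: 36 (3R,4R)-4-{4-(benzyloxy)-3-[(1R,2S)-1-[4-(benzyloxy)-3-methoxyphenyl]-3-(tert-butyldimethylsilyloxy)-1-(triethylsilyloxy)propan-2-yl]-5-methoxybenzyl}-3-{[(2S,3R)-2-[4-(tert-butyldimethylsilyloxy)-3-methoxyphenyl]-3-[(tert-butyldimethylsilyloxy)methyl]-7-methoxy-2,3-dihydrobenzofuran-5-yl]methyl}dihydrofuran-2(3H)-one, via lithium enolate 35 (not isolated)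
Conditions: LiN(SiMe3)2 (1.05 eq), THF, −78 °C; then 34, DMPU, −78 → −30 °C
Reagents that add atoms: none
Why: Alkylation of the γ-butyrolactone lithium enolate 35 by the benzylic bromide; the electrophile enters anti to the β-arylmethyl group, so Cβ (R) sets Cα (R, trans), the established way to trans-2,3-dibenzylbutyrolactones. All hydroxyls are silylated and no other C–H of 20 is acidic enough for LiN(SiMe3)2 at −78 °C.

Step 22
Reactants: 36 triethylsilyl ether from step 21
Product: 37 (3R,4R)-4-{4-(benzyloxy)-3-[(1R,2S)-1-[4-(benzyloxy)-3-methoxyphenyl]-3-(tert-butyldimethylsilyloxy)-1-hydroxypropan-2-yl]-5-methoxybenzyl}-3-{[(2S,3R)-2-[4-(tert-butyldimethylsilyloxy)-3-methoxyphenyl]-3-[(tert-butyldimethylsilyloxy)methyl]-7-methoxy-2,3-dihydrobenzofuran-5-yl]methyl}dihydrofuran-2(3H)-one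
Conditions: PPTS (0.2 eq), MeOH/CH2Cl2 (1:1), 0 °C
Reagents that add atoms: none
Why: Acid-catalysed methanolysis: a triethylsilyl ether is cleaved far faster than primary tert-butyldimethylsilyl ethers, and an aryl silyl ether is the most acid-stable of all, so only the secondary carbinol is unmasked.

Step 23
Reactants: 37 secondary alcohol from step 22
Product: 38 (3R,4R)-4-{4-(benzyloxy)-3-[(2S)-1-[4-(benzyloxy)-3-methoxyphenyl]-3-(tert-butyldimethylsilyloxy)-1-oxopropan-2-yl]-5-methoxybenzyl}-3-{[(2S,3R)-2-[4-(tert-butyldimethylsilyloxy)-3-methoxyphenyl]-3-[(tert-butyldimethylsilyloxy)methyl]-7-methoxy-2,3-dihydrobenzofuran-5-yl]methyl}dihydrofuran-2(3H)-one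
Conditions: Dess–Martin periodinane (1.5 eq), NaHCO3, CH2Cl2, 0 °C → rt
Reagents that add atoms: none
Why: Dess–Martin oxidation of the secondary benzylic alcohol under bicarbonate buffer; the reagent is non-basic, so the methine that becomes α to the ketone (S) is neither enolised nor stripped of its β-silyloxy group.

Step 24
Reactants: 38 silyl-protected ketone from step 23
Product: 39 (3R,4R)-4-{4-(benzyloxy)-3-[(2S)-1-[4-(benzyloxy)-3-methoxyphenyl]-3-hydroxy-1-oxopropan-2-yl]-5-methoxybenzyl}-3-{[(2S,3R)-2-(4-hydroxy-3-methoxyphenyl)-3-(hydroxymethyl)-7-methoxy-2,3-dihydrobenzofuran-5-yl]methyl}dihydrofuran-2(3H)-one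
Conditions: HF·pyridine, pyridine, THF, 0 °C → rt
Reagents that add atoms: none
Why: Fluoride-driven Si–O cleavage with pyridine-buffered HF·pyridine, weakly acidic and non-basic, so that no enolate forms beside the ketone; the two primary silyl ethers and the aryl silyl ether all fall.

Step 25
Reactants: 39 dibenzyl ether from step 24
Product: 40 (3R,4R)-3-{[(2S,3R)-2-(4-hydroxy-3-methoxyphenyl)-3-(hydroxymethyl)-7-methoxy-2,3-dihydrobenzofuran-5-yl]methyl}-4-{4-hydroxy-3-[(2S)-3-hydroxy-1-(4-hydroxy-3-methoxyphenyl)-1-oxopropan-2-yl]-5-methoxybenzyl}dihydrofuran-2(3H)-one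
Conditions: H2 (1 atm), Pd/C, EtOAc, rt
Reagents that add atoms: none
Why: Hydrogenolysis of the two aryl benzyl ethers in a neutral aprotic solvent is much faster than reduction of the electron-rich aryl ketone or cleavage of the dihydrobenzofuran C2–O bond. Nothing acidic or basic touches the labile methine in the last step.

## Compound list

1 | 5-bromovanillin (3-bromo-4-hydroxy-5-methoxybenzaldehyde) | COc1cc(C=O)cc(Br)c1O | starting material
2 | benzyl bromide | BrCc1ccccc1 | starting material
3 | 4-(benzyloxy)-3-bromo-5-methoxybenzaldehyde | COc1cc(C=O)cc(Br)c1OCc1ccccc1 | intermediate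
4 | dimethyl succinate | COC(=O)CCC(=O)OC | starting material
5 | (E)-4-[4-(benzyloxy)-3-bromo-5-methoxyphenyl]-3-(methoxycarbonyl)but-3-enoic acid | COC(=O)/C(CC(=O)O)=C/c1cc(Br)c(OCc2ccccc2)c(OC)c1 | intermediate
6 | (R)-3-[4-(benzyloxy)-3-bromo-5-methoxybenzyl]-4-methoxy-4-oxobutanoic acid | COC(=O)[C@@H](CC(=O)O)Cc1cc(Br)c(OCc2ccccc2)c(OC)c1 | intermediate
7 | potassium (R)-3-[4-(benzyloxy)-3-bromo-5-methoxybenzyl]-4-methoxy-4-oxobutanoate | COC(=O)[C@@H](CC(=O)[O-])Cc1cc(Br)c(OCc2ccccc2)c(OC)c1.[K+] | intermediate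
8 | (R)-3-[4-(benzyloxy)-3-bromo-5-methoxybenzyl]-4-hydroxybutanoic acid | OC[C@@H](CC(=O)O)Cc1cc(Br)c(OCc2ccccc2)c(OC)c1 | intermediate
9 | (R)-4-[4-(benzyloxy)-3-bromo-5-methoxybenzyl]dihydrofuran-2(3H)-one | COc1cc(C[C@H]2COC(=O)C2)cc(Br)c1OCc1ccccc1 | intermediate
10 | (2-tert-butoxy-2-oxoethyl)zinc bromide (sold as a solution; otherwise from tert-butyl bromoacetate and zinc) | CC(C)(C)OC(=O)C[Zn]Br | starting material
11 | tert-butyl 2-[2-(benzyloxy)-3-methoxy-5-{[(3R)-5-oxotetrahydrofuran-3-yl]methyl}phenyl]acetate | COc1cc(C[C@H]2COC(=O)C2)cc(CC(=O)OC(C)(C)C)c1OCc1ccccc1 | intermediate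
12 | 2-[2-(benzyloxy)-3-methoxy-5-{[(3R)-5-oxotetrahydrofuran-3-yl]methyl}phenyl]acetic acid | COc1cc(C[C@H]2COC(=O)C2)cc(CC(=O)O)c1OCc1ccccc1 | intermediate
13 | mixed pivalic anhydride of 12 | COc1cc(C[C@H]2COC(=O)C2)cc(CC(=O)OC(=O)C(C)(C)C)c1OCc1ccccc1 | intermediate
14 | (R)-4-benzyl-3-{2-[2-(benzyloxy)-3-methoxy-5-{[(3R)-5-oxotetrahydrofuran-3-yl]methyl}phenyl]acetyl}oxazolidin-2-one | COc1cc(C[C@H]2COC(=O)C2)cc(CC(=O)N3[C@H](Cc4ccccc4)COC3=O)c1OCc1ccccc1 | intermediate
15 | 4-(benzyloxy)-3-methoxybenzaldehyde (O-benzylvanillin) | COc1cc(C=O)ccc1OCc1ccccc1 | starting material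
16 | (Z)-dibutylboron enolate of 14 | CCCCB(CCCC)O/C(N1[C@H](Cc2ccccc2)COC1=O)=C\c1cc(C[C@H]2COC(=O)C2)cc(OC)c1OCc1ccccc1 | intermediate
17 | (R)-4-benzyl-3-[(2R,3R)-2-{2-(benzyloxy)-3-methoxy-5-{[(3R)-5-oxotetrahydrofuran-3-yl]methyl}phenyl}-3-[4-(benzyloxy)-3-methoxyphenyl]-3-hydroxypropanoyl]oxazolidin-2-one | COc1cc(C[C@H]2COC(=O)C2)cc([C@@H](C(=O)N3[C@H](Cc4ccccc4)COC3=O)[C@@H](O)c3ccc(OCc4ccccc4)c(OC)c3)c1OCc1ccccc1 | intermediate
18 | (R)-4-{4-(benzyloxy)-3-[(1R,2S)-1-[4-(benzyloxy)-3-methoxyphenyl]-1,3-dihydroxypropan-2-yl]-5-methoxybenzyl}dihydrofuran-2(3H)-one | COc1cc(C[C@H]2COC(=O)C2)cc([C@@H](CO)[C@@H](O)c3ccc(OCc4ccccc4)c(OC)c3)c1OCc1ccccc1 | intermediate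
19 | (R)-4-{4-(benzyloxy)-3-[(1R,2S)-1-[4-(benzyloxy)-3-methoxyphenyl]-3-(tert-butyldimethylsilyloxy)-1-hydroxypropan-2-yl]-5-methoxybenzyl}dihydrofuran-2(3H)-one | COc1cc(C[C@H]2COC(=O)C2)cc([C@@H](CO[Si](C)(C)C(C)(C)C)[C@@H](O)c3ccc(OCc4ccccc4)c(OC)c3)c1OCc1ccccc1 | intermediate
20 | (R)-4-{4-(benzyloxy)-3-[(1R,2S)-1-[4-(benzyloxy)-3-methoxyphenyl]-3-(tert-butyldimethylsilyloxy)-1-(triethylsilyloxy)propan-2-yl]-5-methoxybenzyl}dihydrofuran-2(3H)-one | COc1cc(C[C@H]2COC(=O)C2)cc([C@@H](CO[Si](C)(C)C(C)(C)C)[C@@H](O[Si](CC)(CC)CC)c3ccc(OCc4ccccc4)c(OC)c3)c1OCc1ccccc1 | intermediate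
21 | methyl 3-bromo-4-hydroxy-5-methoxybenzoate (methyl 5-bromovanillate) | COC(=O)c1cc(Br)c(O)c(OC)c1 | starting material
22 | methyl 4-(benzyloxy)-3-bromo-5-methoxybenzoate | COC(=O)c1cc(Br)c(OCc2ccccc2)c(OC)c1 | intermediate
23 | methyl 4-(benzyloxy)-3-(2-tert-butoxy-2-oxoethyl)-5-methoxybenzoate | COC(=O)c1cc(CC(=O)OC(C)(C)C)c(OCc2ccccc2)c(OC)c1 | intermediate
24 | 2-[2-(benzyloxy)-3-methoxy-5-(methoxycarbonyl)phenyl]acetic acid | COC(=O)c1cc(CC(=O)O)c(OCc2ccccc2)c(OC)c1 | intermediate
25 | mixed pivalic anhydride of 24 | COC(=O)c1cc(CC(=O)OC(=O)C(C)(C)C)c(OCc2ccccc2)c(OC)c1 | intermediate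
26 | methyl 4-(benzyloxy)-3-{2-[(S)-4-benzyl-2-oxooxazolidin-3-yl]-2-oxoethyl}-5-methoxybenzoate | COC(=O)c1cc(CC(=O)N2[C@@H](Cc3ccccc3)COC2=O)c(OCc2ccccc2)c(OC)c1 | intermediate
27 | (Z)-dibutylboron enolate of 26 | CCCCB(CCCC)O/C(N1[C@@H](Cc2ccccc2)COC1=O)=C\c1cc(C(=O)OC)cc(OC)c1OCc1ccccc1 | intermediate
28 | methyl 4-(benzyloxy)-3-{(2S,3S)-1-[(S)-4-benzyl-2-oxooxazolidin-3-yl]-3-[4-(benzyloxy)-3-methoxyphenyl]-3-hydroxy-1-oxopropan-2-yl}-5-methoxybenzoate | COC(=O)c1cc([C@H](C(=O)N2[C@@H](Cc3ccccc3)COC2=O)[C@H](O)c2ccc(OCc3ccccc3)c(OC)c2)c(OCc2ccccc2)c(OC)c1 | intermediate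
29 | methyl 4-(benzyloxy)-3-{(1S,2R)-1-[4-(benzyloxy)-3-methoxyphenyl]-1,3-dihydroxypropan-2-yl}-5-methoxybenzoate | COC(=O)c1cc([C@H](CO)[C@H](O)c2ccc(OCc3ccccc3)c(OC)c2)c(OCc2ccccc2)c(OC)c1 | intermediate
30 | methyl 3-[(1S,2R)-1,3-dihydroxy-1-(4-hydroxy-3-methoxyphenyl)propan-2-yl]-4-hydroxy-5-methoxybenzoate | COC(=O)c1cc([C@H](CO)[C@H](O)c2ccc(O)c(OC)c2)c(O)c(OC)c1 | intermediate
31 | methyl (2S,3R)-2-(4-hydroxy-3-methoxyphenyl)-3-(hydroxymethyl)-7-methoxy-2,3-dihydrobenzofuran-5-carboxylate | COC(=O)c1cc(OC)c2c(c1)[C@H](CO)[C@@H](c1ccc(O)c(OC)c1)O2 | intermediate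
32 | methyl (2S,3R)-2-[4-(tert-butyldimethylsilyloxy)-3-methoxyphenyl]-3-[(tert-butyldimethylsilyloxy)methyl]-7-methoxy-2,3-dihydrobenzofuran-5-carboxylate | COC(=O)c1cc(OC)c2c(c1)[C@H](CO[Si](C)(C)C(C)(C)C)[C@@H](c1ccc(O[Si](C)(C)C(C)(C)C)c(OC)c1)O2 | intermediate
33 | {(2S,3R)-2-[4-(tert-butyldimethylsilyloxy)-3-methoxyphenyl]-3-[(tert-butyldimethylsilyloxy)methyl]-7-methoxy-2,3-dihydrobenzofuran-5-yl}methanol | OCc1cc(OC)c2c(c1)[C@H](CO[Si](C)(C)C(C)(C)C)[C@@H](c1ccc(O[Si](C)(C)C(C)(C)C)c(OC)c1)O2 | intermediate
34 | (2S,3R)-5-(bromomethyl)-2-[4-(tert-butyldimethylsilyloxy)-3-methoxyphenyl]-3-[(tert-butyldimethylsilyloxy)methyl]-7-methoxy-2,3-dihydrobenzofuran | BrCc1cc(OC)c2c(c1)[C@H](CO[Si](C)(C)C(C)(C)C)[C@@H](c1ccc(O[Si](C)(C)C(C)(C)C)c(OC)c1)O2 | intermediate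
35 | lithium enolate of 20 | [Li]OC1=C[C@@H](Cc2cc([C@@H](CO[Si](C)(C)C(C)(C)C)[C@@H](O[Si](CC)(CC)CC)c3ccc(OCc4ccccc4)c(OC)c3)c(OCc3ccccc3)c(OC)c2)CO1 | intermediate
36 | (3R,4R)-4-{4-(benzyloxy)-3-[(1R,2S)-1-[4-(benzyloxy)-3-methoxyphenyl]-3-(tert-butyldimethylsilyloxy)-1-(triethylsilyloxy)propan-2-yl]-5-methoxybenzyl}-3-{[(2S,3R)-2-[4-(tert-butyldimethylsilyloxy)-3-methoxyphenyl]-3-[(tert-butyldimethylsilyloxy)methyl]-7-methoxy-2,3-dihydrobenzofuran-5-yl]methyl}dihydrofuran-2(3H)-one | COc1cc([C@H](O[Si](CC)(CC)CC)[C@H](CO[Si](C)(C)C(C)(C)C)c2cc(C[C@H]3COC(=O)[C@@H]3Cc3cc(OC)c4c(c3)[C@H](CO[Si](C)(C)C(C)(C)C)[C@@H](c3ccc(O[Si](C)(C)C(C)(C)C)c(OC)c3)O4)cc(OC)c2OCc2ccccc2)ccc1OCc1ccccc1 | intermediate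
37 | (3R,4R)-4-{4-(benzyloxy)-3-[(1R,2S)-1-[4-(benzyloxy)-3-methoxyphenyl]-3-(tert-butyldimethylsilyloxy)-1-hydroxypropan-2-yl]-5-methoxybenzyl}-3-{[(2S,3R)-2-[4-(tert-butyldimethylsilyloxy)-3-methoxyphenyl]-3-[(tert-butyldimethylsilyloxy)methyl]-7-methoxy-2,3-dihydrobenzofuran-5-yl]methyl}dihydrofuran-2(3H)-one | COc1cc([C@H](O)[C@H](CO[Si](C)(C)C(C)(C)C)c2cc(C[C@H]3COC(=O)[C@@H]3Cc3cc(OC)c4c(c3)[C@H](CO[Si](C)(C)C(C)(C)C)[C@@H](c3ccc(O[Si](C)(C)C(C)(C)C)c(OC)c3)O4)cc(OC)c2OCc2ccccc2)ccc1OCc1ccccc1 | intermediate
38 | (3R,4R)-4-{4-(benzyloxy)-3-[(2S)-1-[4-(benzyloxy)-3-methoxyphenyl]-3-(tert-butyldimethylsilyloxy)-1-oxopropan-2-yl]-5-methoxybenzyl}-3-{[(2S,3R)-2-[4-(tert-butyldimethylsilyloxy)-3-methoxyphenyl]-3-[(tert-butyldimethylsilyloxy)methyl]-7-methoxy-2,3-dihydrobenzofuran-5-yl]methyl}dihydrofuran-2(3H)-one | COc1cc(C(=O)[C@H](CO[Si](C)(C)C(C)(C)C)c2cc(C[C@H]3COC(=O)[C@@H]3Cc3cc(OC)c4c(c3)[C@H](CO[Si](C)(C)C(C)(C)C)[C@@H](c3ccc(O[Si](C)(C)C(C)(C)C)c(OC)c3)O4)cc(OC)c2OCc2ccccc2)ccc1OCc1ccccc1 | intermediate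
39 | (3R,4R)-4-{4-(benzyloxy)-3-[(2S)-1-[4-(benzyloxy)-3-methoxyphenyl]-3-hydroxy-1-oxopropan-2-yl]-5-methoxybenzyl}-3-{[(2S,3R)-2-(4-hydroxy-3-methoxyphenyl)-3-(hydroxymethyl)-7-methoxy-2,3-dihydrobenzofuran-5-yl]methyl}dihydrofuran-2(3H)-one | COc1cc(C(=O)[C@H](CO)c2cc(C[C@H]3COC(=O)[C@@H]3Cc3cc(OC)c4c(c3)[C@H](CO)[C@@H](c3ccc(O)c(OC)c3)O4)cc(OC)c2OCc2ccccc2)ccc1OCc1ccccc1 | intermediate
40 | (3R,4R)-3-{[(2S,3R)-2-(4-hydroxy-3-methoxyphenyl)-3-(hydroxymethyl)-7-methoxy-2,3-dihydrobenzofuran-5-yl]methyl}-4-{4-hydroxy-3-[(2S)-3-hydroxy-1-(4-hydroxy-3-methoxyphenyl)-1-oxopropan-2-yl]-5-methoxybenzyl}dihydrofuran-2(3H)-one | COc1cc(C(=O)[C@H](CO)c2cc(C[C@H]3COC(=O)[C@@H]3Cc3cc(OC)c4c(c3)[C@H](CO)[C@@H](c3ccc(O)c(OC)c3)O4)cc(OC)c2O)ccc1O | target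

## Step count and least certain steps

Total step count: 25 (steps 10 and 17 each run two operations without isolation and are counted once). Longest linear sequence: 15 steps (1–10, then 21–25); the second branch (11–20, then 21–25) is equally long.

Step 3 (key step). Most likely failure: incomplete enantioface discrimination, because an aryl group at the alkene terminus sits less snugly in the chiral pocket than the alkyl groups for which this catalyst family is best documented; residual Z isomer would react through a different chelate, and a poorly binding free acid would slow turnover. Fallback (resolution in place of asymmetric catalysis): starting from 5, hydrogenation with the achiral complex [Rh(cod)(dppb)]BF4 should give the racemic half-ester F1. Crystallisation with 1-phenylethylamine should give the 1-phenylethylammonium salt F2 of the R acid, the amine hand being chosen so that the R acid forms the less soluble salt. Dilute HCl then liberates the acid, and the route is rejoined at 6. The same crystallisation would also upgrade material of imperfect enantiomeric purity from step 3.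

Step 9. Most likely failure: competing hydride attack on the γ-lactone (ring opening to a diol) or base-induced retro-aldol cleavage of 17 in the alkaline borohydride medium, since the selectivity rests only on the rate difference between imide and lactone. Fallback (a more electrophilic auxiliary): starting from 12, carbodiimide coupling with (R)-4-benzylthiazolidine-2-thione should give the N-acyl thiazolidinethione F3. Its titanium enolate (TiCl4, iPr2NEt, N-methyl-2-pyrrolidone, CH2Cl2, −78 °C) with 15 should give the syn adduct F4 in the same sense as the boron aldol. The thioimide is cleaved by NaBH4 in EtOH/THF at 0 °C within minutes, well before a lactone reacts, and the route is rejoined at 18.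

Step 21. Most likely failure: slow C-alkylation of the encumbered enolate while the electron-rich benzylic bromide ionises or self-condenses, and proton exchange between product and enolate that erodes the trans ratio or leads to double alkylation. Fallback (aldol addition and deoxygenation in place of alkylation): starting from 33, MnO2 in CH2Cl2 should give the aldehyde F5. Addition of lithium enolate 35 (from 20) at −78 °C, again anti to the β-substituent, should give the hydroxy lactone F6 as a pair of carbinol epimers. Conversion into the O-phenyl thionocarbonate F7 (PhOC(S)Cl, pyridine) and Barton–McCombie reduction (Bu3SnH, AIBN, toluene, 80 °C) removes the extra oxygen, and the route is rejoined at 36.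

Step 24. Most likely failure: E1cB loss of the β-silyloxy group or enolisation-driven epimerisation of the α-aryl methine while fluoride is in contact with the β-silyloxy ketone, made worse by slow cleavage of the aryl silyl ether, which prolongs exposure. Fallback (desilylate before the ketone exists, then oxidise chemoselectively): starting from 36, AcOH/THF/H2O at 40 °C should remove the triethylsilyl and both primary silyl ethers but not the aryl silyl ether, giving the triol F8. MnO2 in CH2Cl2 oxidises only the benzylic secondary alcohol, giving the hydroxy ketone F9, which never carries a β-leaving group. Brief treatment with KF in MeOH at 0 °C (or acetic acid-buffered tetrabutylammonium fluoride) removes the aryl silyl ether, and the route is rejoined at 39.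

## Further compounds

F1 | step 3 | racemic 3-[4-(benzyloxy)-3-bromo-5-methoxybenzyl]-4-methoxy-4-oxobutanoic acid | COC(=O)C(CC(=O)O)Cc1cc(Br)c(OCc2ccccc2)c(OC)c1
F2 | step 3 | 1-phenylethylammonium (R)-3-[4-(benzyloxy)-3-bromo-5-methoxybenzyl]-4-methoxy-4-oxobutanoate (the amine, a single enantiomer, is drawn without its configuration) | COC(=O)[C@@H](CC(=O)[O-])Cc1cc(Br)c(OCc2ccccc2)c(OC)c1.CC([NH3+])c1ccccc1
F3 | step 9 | (R)-4-benzyl-3-{2-[2-(benzyloxy)-3-methoxy-5-{[(3R)-5-oxotetrahydrofuran-3-yl]methyl}phenyl]acetyl}thiazolidine-2-thione | COc1cc(C[C@H]2COC(=O)C2)cc(CC(=O)N3[C@H](Cc4ccccc4)CSC3=S)c1OCc1ccccc1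
F4 | step 9 | (R)-4-benzyl-3-[(2R,3R)-2-{2-(benzyloxy)-3-methoxy-5-{[(3R)-5-oxotetrahydrofuran-3-yl]methyl}phenyl}-3-[4-(benzyloxy)-3-methoxyphenyl]-3-hydroxypropanoyl]thiazolidine-2-thione | COc1cc(C[C@H]2COC(=O)C2)cc([C@@H](C(=O)N3[C@H](Cc4ccccc4)CSC3=S)[C@@H](O)c3ccc(OCc4ccccc4)c(OC)c3)c1OCc1ccccc1
F5 | step 21 | (2S,3R)-2-[4-(tert-butyldimethylsilyloxy)-3-methoxyphenyl]-3-[(tert-butyldimethylsilyloxy)methyl]-7-methoxy-2,3-dihydrobenzofuran-5-carbaldehyde | O=Cc1cc(OC)c2c(c1)[C@H](CO[Si](C)(C)C(C)(C)C)[C@@H](c1ccc(O[Si](C)(C)C(C)(C)C)c(OC)c1)O2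
F6 | step 21 | analogue of 36 with a hydroxyl on the ring C benzylic carbon next to the lactone α-carbon (both carbinol epimers) | COc1cc([C@H](O[Si](CC)(CC)CC)[C@H](CO[Si](C)(C)C(C)(C)C)c2cc(C[C@H]3COC(=O)[C@@H]3C(O)c3cc(OC)c4c(c3)[C@H](CO[Si](C)(C)C(C)(C)C)[C@@H](c3ccc(O[Si](C)(C)C(C)(C)C)c(OC)c3)O4)cc(OC)c2OCc2ccccc2)ccc1OCc1ccccc1
F7 | step 21 | O-phenyl thionocarbonate of F6 | COc1cc([C@H](O[Si](CC)(CC)CC)[C@H](CO[Si](C)(C)C(C)(C)C)c2cc(C[C@H]3COC(=O)[C@@H]3C(OC(=S)Oc5ccccc5)c3cc(OC)c4c(c3)[C@H](CO[Si](C)(C)C(C)(C)C)[C@@H](c3ccc(O[Si](C)(C)C(C)(C)C)c(OC)c3)O4)cc(OC)c2OCc2ccccc2)ccc1OCc1ccccc1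
F8 | step 24 | (3R,4R)-4-{4-(benzyloxy)-3-[(1R,2S)-1-[4-(benzyloxy)-3-methoxyphenyl]-1,3-dihydroxypropan-2-yl]-5-methoxybenzyl}-3-{[(2S,3R)-2-[4-(tert-butyldimethylsilyloxy)-3-methoxyphenyl]-3-(hydroxymethyl)-7-methoxy-2,3-dihydrobenzofuran-5-yl]methyl}dihydrofuran-2(3H)-one | COc1cc([C@H](O)[C@H](CO)c2cc(C[C@H]3COC(=O)[C@@H]3Cc3cc(OC)c4c(c3)[C@H](CO)[C@@H](c3ccc(O[Si](C)(C)C(C)(C)C)c(OC)c3)O4)cc(OC)c2OCc2ccccc2)ccc1OCc1ccccc1
F9 | step 24 | (3R,4R)-4-{4-(benzyloxy)-3-[(2S)-1-[4-(benzyloxy)-3-methoxyphenyl]-3-hydroxy-1-oxopropan-2-yl]-5-methoxybenzyl}-3-{[(2S,3R)-2-[4-(tert-butyldimethylsilyloxy)-3-methoxyphenyl]-3-(hydroxymethyl)-7-methoxy-2,3-dihydrobenzofuran-5-yl]methyl}dihydrofuran-2(3H)-one | COc1cc(C(=O)[C@H](CO)c2cc(C[C@H]3COC(=O)[C@@H]3Cc3cc(OC)c4c(c3)[C@H](CO)[C@@H](c3ccc(O[Si](C)(C)C(C)(C)C)c(OC)c3)O4)cc(OC)c2OCc2ccccc2)ccc1OCc1ccccc1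
A1 | alternative 1 | pentakis(tert-butyldimethylsilyl) ether of 40 | COc1cc(C(=O)[C@H](CO[Si](C)(C)C(C)(C)C)c2cc(C[C@H]3COC(=O)[C@@H]3Cc3cc(OC)c4c(c3)[C@H](CO[Si](C)(C)C(C)(C)C)[C@@H](c3ccc(O[Si](C)(C)C(C)(C)C)c(OC)c3)O4)cc(OC)c2O[Si](C)(C)C(C)(C)C)ccc1O[Si](C)(C)C(C)(C)C
A2 | alternative 1 | S-ethyl thioester of the ring B arm acid (skeleton of 40 without ring A, four silyl ethers) | CCSC(=O)[C@H](CO[Si](C)(C)C(C)(C)C)c1cc(C[C@H]2COC(=O)[C@@H]2Cc2cc(OC)c3c(c2)[C@H](CO[Si](C)(C)C(C)(C)C)[C@@H](c2ccc(O[Si](C)(C)C(C)(C)C)c(OC)c2)O3)cc(OC)c1O[Si](C)(C)C(C)(C)C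
A3 | alternative 1 | [4-(tert-butyldimethylsilyloxy)-3-methoxyphenyl]boronic acid | COc1cc(B(O)O)ccc1O[Si](C)(C)C(C)(C)C
A4 | alternative 2 | methyl (2S,3R)-2-[4-(benzyloxy)-3-methoxyphenyl]-5-(dimethoxymethyl)-7-methoxy-2,3-dihydrobenzofuran-3-carboxylate (2,3-cis) | COC(OC)c1cc(OC)c2c(c1)[C@@H](C(=O)OC)[C@@H](c1ccc(OCc3ccccc3)c(OC)c1)O2
A5 | alternative 2 | methyl 2-[4-(benzyloxy)-3-methoxyphenyl]-5-(dimethoxymethyl)-7-methoxybenzofuran-3-carboxylate | COC(OC)c1cc(OC)c2oc(-c3ccc(OCc4ccccc4)c(OC)c3)c(C(=O)OC)c2c1
A6 | alternative 3 | methyl (2S,3S)-3-[4-(benzyloxy)-3-methoxyphenyl]-2-[5-bromo-3-methoxy-2-(methoxymethoxy)phenyl]-3-hydroxypropanoate | COC(=O)[C@H]([C@H](O)c1ccc(OCc2ccccc2)c(OC)c1)c1cc(Br)cc(OC)c1OCOC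
A7 | alternative 3 | racemic methyl 3-[4-(benzyloxy)-3-methoxyphenyl]-2-[5-bromo-3-methoxy-2-(methoxymethoxy)phenyl]-3-oxopropanoate | COC(=O)C(C(=O)c1ccc(OCc2ccccc2)c(OC)c1)c1cc(Br)cc(OC)c1OCOC
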